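**Retrosynthetic overview**
1. Target 17 ⇐ its 8‑O‑methyl ether 15 (chelation‑assisted demethylation as the last step).
2. 15 ⇐ pentenyl lactone 10 + (E)‑1‑iododec‑1‑ene 13 (B‑alkyl Suzuki coupling; the E geometry is fixed beforehand by hydrozirconation of dec‑1‑yne).
3. 10 ⇐ allyl lactone 8 (hydroboration, then B‑alkyl Suzuki coupling with vinyl bromide as a two‑carbon homologation).
4. 8 ⇐ arylacetaldehyde 5 + allyl unit: the key C3–C1′ bond and the (R) carbinol come from an intermolecular asymmetric carbonyl allylation; the lactone ring, the only ring built, closes directly afterwards (the benzene ring is bought).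
5. 5 ⇐ methyl 2‑hydroxy‑6‑methoxybenzoate 1 (triflate, Stille allylation, ozonolysis).

Assumption: the SMILES is read as (3R) with a (6′E) side‑chain alkene; reagent solutions (the allylborane in pentane, 9‑BBN in THF, vinyl bromide in THF) are bought and not numbered.

**Route**

Step 1
Reactants: 1 methyl 2‑hydroxy‑6‑methoxybenzoate
Product: 2 methyl 2‑methoxy‑6‑(trifluoromethanesulfonyloxy)benzoate
Conditions: Tf2O (1.2 equiv), pyridine (2.5 equiv), CH2Cl2, 0 °C → rt
Reagents that add atoms: trifluoromethanesulfonic anhydride, O=S(=O)(OS(=O)(=O)C(F)(F)F)C(F)(F)F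
Why: O‑sulfonylation (triflation) of the salicylate phenol turns it into an aryl triflate ready for cross‑coupling, with the ester and the methyl ether untouched.

Step 2
Reactants: 2 methyl 2‑methoxy‑6‑(trifluoromethanesulfonyloxy)benzoate
Product: 3 methyl 2‑methoxy‑6‑(prop‑2‑en‑1‑yl)benzoate
Conditions: allylSnBu3 (1.2 equiv), Pd(PPh3)4 (5 mol%), LiCl (3 equiv), DMF, 90 °C
Reagents that add atoms: allyltributylstannane, C=CC[Sn](CCCC)(CCCC)CCCC
Why: Stille cross‑coupling, in which LiCl‑assisted oxidative addition of the aryl triflate to zerovalent palladium, allyl transfer from tin and reductive elimination give the allyl arene without touching the ester.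

Step 3
Reactants: 3 methyl 2‑methoxy‑6‑(prop‑2‑en‑1‑yl)benzoate
Product: 5 methyl 2‑methoxy‑6‑(2‑oxoethyl)benzoate, via ozonide 4 (not isolated)
Conditions: O3, CH2Cl2, −78 °C (stop at first blue colour, purge with N2); then PPh3 (1.2 equiv), −78 °C → rt; use 5 at once
Reagents that add atoms: ozone, [O-][O+]=O
Why: Ozonolysis of the terminal alkene, which reacts far faster than the ester‑deactivated anisole ring, followed by reductive cleavage of the ozonide gives the arylacetaldehyde.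

Step 4
Reactants: 5 methyl 2‑methoxy‑6‑(2‑oxoethyl)benzoate
Product: 8 (3R)‑8‑methoxy‑3‑(prop‑2‑en‑1‑yl)isochroman‑1‑one, via borinate 6 (not isolated), via hydroxy ester 7 (not isolated)
Conditions: lIpc2B(allyl) (1 M in pentane, 1.3 equiv), Et2O, −100 → −78 °C; then pH 7 phosphate buffer, MeOH, 30% H2O2, 0 °C → rt; then p‑TsOH·H2O (10 mol%), toluene, 60 °C
Reagents that add atoms: B‑allyldiisopinocampheylborane of the (−)‑α‑pinene series, lIpc2B(allyl), sold as (+)‑Ipc2B(allyl), C=CCB([C@H]1C[C@H]2C[C@@H]([C@@H]1C)C2(C)C)[C@H]1C[C@H]2C[C@@H]([C@@H]1C)C2(C)C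
Why: Brown asymmetric carbonyl allylation, in which the allylborane adds through a closed chair transition state to the Re face of the aldehyde and so sets the (R) carbinol that becomes C3, after which the δ‑hydroxy ester closes to the six‑membered lactone by acid‑catalysed transesterification at the acyl carbon with retention.

Step 5
Reactants: 8 (3R)‑8‑methoxy‑3‑(prop‑2‑en‑1‑yl)isochroman‑1‑one
Product: 10 (3R)‑8‑methoxy‑3‑(pent‑4‑en‑1‑yl)isochroman‑1‑one, via alkylborane 9 (not isolated)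
Conditions: 9‑BBN (0.5 M in THF, 1.5 equiv), 0 °C → rt; then 3 M aq K3PO4 (3 equiv), vinyl bromide (1 M in THF, 4 equiv), PdCl2(dppf) (5 mol%), AsPh3 (5 mol%), DMF, rt, closed flask
Reagents that add atoms: vinyl bromide, C=CBr
Why: Anti‑Markovnikov hydroboration with 9‑BBN, which does not reduce the lactone, followed by B‑alkyl Suzuki–Miyaura coupling with vinyl bromide lengthens the chain by two carbons and leaves a new terminal alkene while the stereocentre is untouched.

Step 6
Reactants: 11 dec‑1‑yne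
Product: 13 (E)‑1‑iododec‑1‑ene, via alkenylzirconocene 12 (not isolated)
Conditions: Cp2Zr(H)Cl (1.2 equiv), THF, rt, dark; then I2 (1.2 equiv), 0 °C
Reagents that add atoms: iodine, [I][I]
Why: Hydrozirconation adds Zr–H syn across the terminal alkyne with zirconium at the terminal carbon, and iodinolysis of the carbon–zirconium bond goes with retention, giving the (E)‑vinyl iodide in >98% geometric purity.

Step 7
Reactants: 10 (3R)‑8‑methoxy‑3‑(pent‑4‑en‑1‑yl)isochroman‑1‑one; 13 (E)‑1‑iododec‑1‑ene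
Product: 15 (3R)‑8‑methoxy‑3‑[(6E)‑pentadec‑6‑en‑1‑yl]isochroman‑1‑one, via alkylborane 14 (not isolated)
Conditions: 9‑BBN (0.5 M in THF, 1.5 equiv), rt; then 3 M aq K3PO4 (3 equiv), 13 (1.2 equiv), PdCl2(dppf) (5 mol%), AsPh3 (5 mol%), DMF, rt
Reagents that add atoms: none
Why: B‑alkyl Suzuki–Miyaura coupling joins the primary alkylborane to the vinyl iodide with complete retention of the E geometry, and the mild phosphate base leaves the lactone and the stereocentre alone.

Step 8
Reactants: 15 (3R)‑8‑methoxy‑3‑[(6E)‑pentadec‑6‑en‑1‑yl]isochroman‑1‑one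
Product: 17 (3R)‑8‑hydroxy‑3‑[(6E)‑pentadec‑6‑en‑1‑yl]isochroman‑1‑one, via dichloroborinate 16 (not isolated)
Conditions: BCl3 (1 M in CH2Cl2, 2.5 equiv), CH2Cl2, −78 → 0 °C; then H2O
Reagents that add atoms: none
Why: Chelation‑assisted Lewis‑acid ether cleavage, in which BCl3 binds between the lactone carbonyl and the peri methoxy group and chloride removes the methyl group at low temperature, conditions under which the isolated alkene and the C3 stereocentre are expected to survive.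

**Compound list**
1 | methyl 2‑hydroxy‑6‑methoxybenzoate | COC(=O)c1c(O)cccc1OC | starting material
2 | methyl 2‑methoxy‑6‑(trifluoromethanesulfonyloxy)benzoate | COC(=O)c1c(OS(=O)(=O)C(F)(F)F)cccc1OC | intermediate
3 | methyl 2‑methoxy‑6‑(prop‑2‑en‑1‑yl)benzoate | COC(=O)c1c(CC=C)cccc1OC | intermediate
4 | methyl 2‑methoxy‑6‑[(1,2,4‑trioxolan‑3‑yl)methyl]benzoate (secondary ozonide, formed in the flask) | COC(=O)c1c(CC2OCOO2)cccc1OC | intermediate
5 | methyl 2‑methoxy‑6‑(2‑oxoethyl)benzoate | COC(=O)c1c(CC=O)cccc1OC | intermediate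
6 | methyl 2‑[(2R)‑2‑(diisopinocampheylboryloxy)pent‑4‑en‑1‑yl]‑6‑methoxybenzoate (borinate, formed in the flask) | C=CC[C@@H](OB([C@H]1C[C@H]2C[C@@H]([C@@H]1C)C2(C)C)[C@H]1C[C@H]2C[C@@H]([C@@H]1C)C2(C)C)Cc1cccc(OC)c1C(=O)OC | intermediate
7 | methyl 2‑[(2R)‑2‑hydroxypent‑4‑en‑1‑yl]‑6‑methoxybenzoate (formed in the flask) | C=CC[C@@H](O)Cc1cccc(OC)c1C(=O)OC | intermediate
8 | (3R)‑8‑methoxy‑3‑(prop‑2‑en‑1‑yl)isochroman‑1‑one | C=CC[C@@H]1Cc2cccc(OC)c2C(=O)O1 | intermediate
9 | (3R)‑3‑[3‑(9‑borabicyclo[3.3.1]nonan‑9‑yl)propyl]‑8‑methoxyisochroman‑1‑one (formed in the flask) | C1CCC2CCCC1B2CCC[C@@H]1Cc2cccc(OC)c2C(=O)O1 | intermediate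
10 | (3R)‑8‑methoxy‑3‑(pent‑4‑en‑1‑yl)isochroman‑1‑one | C=CCCC[C@@H]1Cc2cccc(OC)c2C(=O)O1 | intermediate
11 | dec‑1‑yne | CCCCCCCCC#C | starting material
12 | chloro[(E)‑dec‑1‑en‑1‑yl]zirconocene, Cp2Zr(Cl)(CH=CH‑C8H17) (formed in the flask) | CCCCCCCC/C=C/[Zr](Cl)(C1C=CC=C1)C1C=CC=C1 | intermediate
13 | (E)‑1‑iododec‑1‑ene | CCCCCCCC/C=C/I | intermediate
14 | (3R)‑3‑[5‑(9‑borabicyclo[3.3.1]nonan‑9‑yl)pentyl]‑8‑methoxyisochroman‑1‑one (formed in the flask) | C1CCC2CCCC1B2CCCCC[C@@H]1Cc2cccc(OC)c2C(=O)O1 | intermediate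
15 | (3R)‑8‑methoxy‑3‑[(6E)‑pentadec‑6‑en‑1‑yl]isochroman‑1‑one | CCCCCCCC/C=C/CCCCC[C@@H]1Cc2cccc(OC)c2C(=O)O1 | intermediate
16 | (3R)‑8‑(dichloroboryloxy)‑3‑[(6E)‑pentadec‑6‑en‑1‑yl]isochroman‑1‑one (formed in the flask) | CCCCCCCC/C=C/CCCCC[C@@H]1Cc2cccc(OB(Cl)Cl)c2C(=O)O1 | intermediate
17 | (3R)‑8‑hydroxy‑3‑[(6E)‑pentadec‑6‑en‑1‑yl]isochroman‑1‑one | CCCCCCCC/C=C/CCCCC[C@@H]1Cc2cccc(O)c2C(=O)O1 | target

**Totals**
Total step count: 8. Longest linear sequence: 7 steps (steps 1–5, 7 and 8, from 1 to 17); step 6 is a one‑step side branch.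

**Three steps most likely to fail**

Step 4, the asymmetric allylation. Aldehyde 5 is an enolisable arylacetaldehyde, and allylborations of this aldehyde class typically give 92–96% ee, not a single enantiomer outright. If the ee cannot be raised by recrystallising 8, the fallback sets out from 3 and comes back at 8. Epoxidation of 3 with mCPBA (CH2Cl2, 0 °C → rt) gives racemic methyl 2‑methoxy‑6‑(oxiran‑2‑ylmethyl)benzoate F1. Hydrolytic kinetic resolution of F1 with (salen)Co(OAc) (trivalent cobalt, 0.5 mol%) and 0.55 equiv of water leaves methyl 2‑methoxy‑6‑{[(2S)‑oxiran‑2‑yl]methyl}benzoate F2 in ≥99% ee. The (S,S) catalyst is expected to consume the (R)‑epoxide, by analogy with simple 1‑alkyl oxiranes; this antipode assignment should be confirmed on a small scale. Vinylmagnesium bromide with CuBr·SMe2 (10 mol%, THF, −40 °C) opens F2 at the terminal carbon. The alkoxide of 7 that results lactonises to 8 (a trace of p‑TsOH completes it).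

Step 5, the B‑alkyl Suzuki coupling with vinyl bromide. The electrophile is volatile; protodeboronation or β‑hydride elimination would give a propyl by‑product, and unreacted 8 is hard to separate from 10. The fallback sets out from 8 and comes back at 10. Cross‑metathesis of 8 with acrolein (5 equiv) uses the second‑generation Hoveyda–Grubbs catalyst, RuCl2(H2IMes)(=CH‑C6H4‑2‑OiPr) (5 mol%, CH2Cl2, 40 °C). It gives (2E)‑4‑[(3R)‑8‑methoxy‑1‑oxoisochroman‑3‑yl]but‑2‑enal F3. Hydrogenation (H2, 1 atm, Pd/C, EtOAc) of the conjugated C=C gives 4‑[(3R)‑8‑methoxy‑1‑oxoisochroman‑3‑yl]butanal F4. Wittig methylenation (Ph3PCH3Br, KHMDS, THF, −78 → 0 °C) then gives 10.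

Step 8, the final demethylation. BCl3 and the HCl formed on work‑up could hydrochlorinate or isomerise the internal E alkene, giving isomers that cannot be separated from the target. The fallback sets out from 10 and comes back at 17, moving the demethylation to the terminal‑alkene stage, where any damage gives separable by‑products. BCl3 (CH2Cl2, −78 → 0 °C) converts 10 through (3R)‑8‑(dichloroboryloxy)‑3‑(pent‑4‑en‑1‑yl)isochroman‑1‑one F5 into (3R)‑8‑hydroxy‑3‑(pent‑4‑en‑1‑yl)isochroman‑1‑one F6. Hydroboration with 2.5 equiv of 9‑BBN, one equivalent being used up by the phenol, gives the O,C‑bis(9‑borabicyclo[3.3.1]nonan‑9‑yl) derivative F7. Coupling of F7 with 13 under the conditions of step 7, with extra aqueous K3PO4, gives 17 directly.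

**Further compounds**
F1 | step 4 | methyl 2‑methoxy‑6‑(oxiran‑2‑ylmethyl)benzoate (racemic) | COC(=O)c1c(CC2CO2)cccc1OC
F2 | step 4 | methyl 2‑methoxy‑6‑{[(2S)‑oxiran‑2‑yl]methyl}benzoate | COC(=O)c1c(C[C@H]2CO2)cccc1OC
F3 | step 5 | (2E)‑4‑[(3R)‑8‑methoxy‑1‑oxoisochroman‑3‑yl]but‑2‑enal | O=C/C=C/C[C@@H]1Cc2cccc(OC)c2C(=O)O1
F4 | step 5 | 4‑[(3R)‑8‑methoxy‑1‑oxoisochroman‑3‑yl]butanal | O=CCCC[C@@H]1Cc2cccc(OC)c2C(=O)O1
F5 | step 8 | (3R)‑8‑(dichloroboryloxy)‑3‑(pent‑4‑en‑1‑yl)isochroman‑1‑one | C=CCCC[C@@H]1Cc2cccc(OB(Cl)Cl)c2C(=O)O1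
F6 | step 8 | (3R)‑8‑hydroxy‑3‑(pent‑4‑en‑1‑yl)isochroman‑1‑one | C=CCCC[C@@H]1Cc2cccc(O)c2C(=O)O1
F7 | step 8 | (3R)‑3‑[5‑(9‑borabicyclo[3.3.1]nonan‑9‑yl)pentyl]‑8‑(9‑borabicyclo[3.3.1]nonan‑9‑yloxy)isochroman‑1‑one | C1CCC2CCCC1B2CCCCC[C@@H]1Cc2cccc(OB3C4CCCC3CCC4)c2C(=O)O1
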